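## Structural features

The target is a flavanone. Benzo ring A (C4a to C8a, methoxy groups on C7 and C8) is fused to the dihydropyranone ring C (O1, C2, C3, C4, C4a, C8a), and ring B, a 3-hydroxy-4,5-dimethoxyphenyl group, sits on C2. C2 is the only stereocentre (S, from O1 > C1' > C3 > H), so no neighbouring centre and no relative configuration has to be controlled. C2 is benzylic, bonded to the aryl ether oxygen O1 and β to the C4 ketone, and this makes it fragile. Base opens ring C by E1cB loss of the O1 phenoxide to the 2'-hydroxychalcone and recloses it without memory of configuration, strong acid can ionise C2–O1, and the same bond is a benzylic ether open to hydrogenolysis. Four of the five phenolic oxygens are methyl ethers and one (3') is free, so that one needs a mask that comes off under neutral conditions. The skeleton is classical; the real difficulty is to make the lone, labile C2 centre as one enantiomer and keep it through the unmasking. The feature exploited is that C4a=C8a of ring A, O1 and C2 form a 2-oxadiene once C2 is a cation (an O-aryl oxocarbenium ion), and that C4a is the only unsubstituted carbon ortho to O1 and lies para to the 7-methoxy group. A two-carbon C3–C4 donor at the carboxyl oxidation level can therefore add at C2 and close on C4a, which gives ring C, the C2 centre and the C4 carbonyl level in one event.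

## Logic of the disconnections

13 to 12: the free 3'-OH is traced back to its benzyl ether (the O–CH2Ph bond is the one cleaved forward). A free phenol would intercept the cations of the annulation, and a mask that leaves by neutral hydrogenolysis avoids base at the C2 centre. The forward step must cleave this primary benzylic C–O bond without touching the secondary benzylic C2–O1 bond or the C4 ketone.

12 to 11: the C4 carbonyl is traced back to a diethyl ketal (two C4–OEt bonds). This is the form in which the annulation delivers C4, so no redox adjustment follows the stereo-defining step. The forward hydrolysis must be mild enough to leave C2–O1 closed.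

11 to 7 and 8: C2–C3 and C4–C4a are cut together. This removes ring C, both new C–C bonds and the stereocentre in one stroke. It leaves 8 as the two-carbon piece and 7, in which rings A and B are joined only through one acetal carbon and whose own stereocentre is erased on ionisation, so the racemate suffices. The acetate on that carbon is chosen because it leaves more readily than the aryloxide, so that only the aryloxy cation can form. The forward step needs a chiral counter-anion to choose one face of a planar, acyclic cation, and ring closure on C4a must outrun every other fate of the C4 cation.

7 to 5: the C2–H bond and the O–acetyl bond are cut, which takes the acetal carbon back to the carboxyl carbon of an aryl ester. The ester already holds the C–OAr bond that cannot be made by adding a phenol to an aldehyde. The forward hydride addition must stop at the tetrahedral aluminate, and this must be acetylated before it collapses.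

5 to 3 and 4: the acyl C–O bond of the ester is cut, a convergent union of the ring A phenol with the ring B acid. The forward step is a routine dehydrative coupling.

3 to 1: the O–CH2Ph bond is cut, which leads to the commercial hydroxy acid. Forward, both acidic sites are alkylated and the ester is cleaved again in the same flask (through 2).

## Other disconnections considered

Alternative 1: The cut removes C4a–C4, C3–C4 and O1–C2, so ring C is assembled from 6-iodo-2,3-dimethoxyphenol A2, carbon monoxide and the ring B alkyne A3. Forward, PdCl2(PPh3)2 in diethylamine would let zerovalent palladium insert into the C–I bond, take up CO, couple the acyl-palladium species with A3 and let the phenol oxygen close 6-endo-dig onto the triple bond, giving flavone A1.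
- In favour: three bonds from three simple components, every elementary step well precedented, regiochemistry fixed by the iodine.
- Against: A1 is flat at C2, so the stereocentre still has to be made by an enantioselective 1,4-reduction of an electron-rich flavone that must stop at 12. Further drawbacks are toxic CO, possible 5-exo-dig closure to an aurone, an iodination of 4 that must go ortho and not para to the hydroxyl, and a homologation to reach A3.
- Comparison: on structure A1 matches 11 in the oxidation level of C4 but lacks the sp3 C2. On mechanistic certainty of the ring-forming step the alternative is the better plan, and on convergence it is the equal. On step economy it needs about seven to eight operations against six, because the asymmetric reduction is an extra step.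

Alternative 2: The cut removes O1–C2 and C3–C4. Forward, a chiral N-triflyl phosphoramide would release the 4-methoxy ortho-quinone methide A7 from the salicylaldehyde dimethyl acetal A5, and A7 would add to the ring B styrene A6 in a [4+2] sense to give the cis-4-methoxyflavan A4.
- In favour: C2 is set in the ring-forming event as in the chosen plan, the partners are one to two steps from catalogue aldehydes, and acid-catalysed asymmetric cycloadditions of ortho-quinone methides with styrenes are an established class. On precedent for the key step this alternative is therefore the better.
- Against: C4 arrives as a methyl ether at the alcohol level, so its stereocentre is made only to be destroyed, and two further operations (ether to alcohol, alcohol to ketone) are needed next to an oxidisable benzylic C2–H. A6 is also a weak π-donor, because its para oxygen is twisted out of conjugation by its two neighbours, whereas 8 is among the strongest neutral carbon nucleophiles.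
- Comparison: structurally A4 and 11 differ only at C4, where 11 is already at the right level. Mechanistically both rely on a chiral anion paired with a cationic heterodiene. Step count is about seven against six.

Alternative 3: The cut removes C8a–O1. Forward, the (S)-hydroxy dioxolane A9 would cyclise under Pd(OAc)2, a bulky di-tert-butyl biaryl phosphine and Cs2CO3: zerovalent palladium inserts into the C–Br bond, the alkoxide binds to divalent palladium and reductive elimination forms the aryl ether, giving the ethylene ketal A8.
- In favour: the stereocentre is made beforehand by dependable carbonyl chemistry and is not touched in the ring closure, the ketal blocks the elimination to a chalcone, and intramolecular palladium aryl etherification of secondary alcohols is known. On stereochemical security the alternative is the better, and on the final unmasking (ketal hydrolysis, debenzylation) it is the equal.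
- Against: the bromide is flanked on both sides and electron-rich, so oxidative addition is slow; the palladium alkoxide of a secondary benzylic alcohol can undergo β-hydride elimination; and A9 needs a long linear sequence (regioselective bromination, aldol-type C–C bond, ketalisation of a β-oxygenated ketone without dehydration, asymmetric reduction).
- Comparison: the key step forms one C–O bond, whereas the chosen step forms two C–C bonds, the ring and the stereocentre. The step count would be close to double.

Key step: step 4

Assumption: which antipode of the imidodiphosphorimidate delivers the 2S series cannot be derived from first principles; it is to be fixed by a first trial with both antipodes, and the formulas below show the intended 2S series.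

## Route

Step 1
Reactants: 1 3-hydroxy-4,5-dimethoxybenzoic acid
Product: 3 3-benzyloxy-4,5-dimethoxybenzoic acid, via benzyl 3-benzyloxy-4,5-dimethoxybenzoate 2 (not isolated)
Conditions: BnBr (2.3 equiv), K2CO3, acetone, reflux; evaporate; 2 M aq. NaOH, MeOH, 60 °C; 1 M HCl to pH 2
Reagents that add atoms: benzyl bromide BrCc1ccccc1; sodium hydroxide [Na+].[OH-]
Why: Williamson alkylation of phenoxide and carboxylate gives 2, and saponification of the benzyl ester in the same flask returns the acid while the aryl benzyl ether is inert to hydroxide.

Step 2
Reactants: 3 3-benzyloxy-4,5-dimethoxybenzoic acid; 4 2,3-dimethoxyphenol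
Product: 5 2,3-dimethoxyphenyl 3-benzyloxy-4,5-dimethoxybenzoate
Conditions: EDC·HCl, DMAP (cat.), CH2Cl2, 0 °C to rt
Reagents that add atoms: none
Why: Steglich esterification; DMAP carries the activated acyl group to the moderately hindered phenol, and no other nucleophile is present.

Step 3
Reactants: 5 2,3-dimethoxyphenyl 3-benzyloxy-4,5-dimethoxybenzoate
Product: 7 racemic (3-benzyloxy-4,5-dimethoxyphenyl)(2,3-dimethoxyphenoxy)methyl acetate, via aluminium hemiacetal 6 (not isolated)
Conditions: i-Bu2AlH (1.1 equiv), CH2Cl2, −78 °C; then pyridine, DMAP, Ac2O, −78 to −20 °C; aq. potassium sodium tartrate work-up; short plug of Et3N-washed silica, used at once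
Reagents that add atoms: acetic anhydride CC(=O)OC(C)=O
Why: Reductive acetylation of an ester (Rychnovsky type): one hydride adds at −78 °C to give the tetrahedral aluminate 6, which the low temperature and chelation of aluminium by the ortho-methoxy oxygen should hold until it is acetylated in place. The acetal carbon forms as a racemate, which is all the next step needs.

Step 4
Reactants: 7 racemic (3-benzyloxy-4,5-dimethoxyphenyl)(2,3-dimethoxyphenoxy)methyl acetate; 8 ketene diethyl acetal
Product: 11 (2S)-2-(3-benzyloxy-4,5-dimethoxyphenyl)-4,4-diethoxy-7,8-dimethoxychromane, via aryloxy carbenium ion 9 (not isolated), via diethoxycarbenium ion 10 (not isolated)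
Conditions: chiral imidodiphosphorimidate (IDPi, BINOL-derived, N-triflyl core, 3 mol%), 8 (2.2 equiv, added slowly), toluene/CH2Cl2, 4 Å MS, −60 to −20 °C; then Et3N
Reagents that add atoms: none
Why: Proposed new method: the chiral acid, or the 1,1-diethoxyethyl cation that it forms at once with 8, takes acetate from racemic 7 and leaves the planar aryloxy carbenium ion 9 as a contact ion pair with the confined imidodiphosphorimidate anion, so both enantiomers of 7 converge; the nucleophilic CH2 of 8 then attacks C2 in the enantio-determining step and gives diethoxycarbenium ion 10. Ring C closes from 10 by an intramolecular Friedel–Crafts alkylation, 6-exo-trig at the cationic C4 with the C4a=C8a bond of the arene inside the new six-membered ring, and loss of the C4a proton to a further molecule of 8 rearomatises ring A; overall this is a stepwise polar [4+2] of the cationic 2-oxadiene C4a=C8a–O1=C2 with the ketene acetal. The closest known reaction types are the achiral Lewis acid-mediated oxa-Povarov annulation of aryl oxocarbenium ions with alkenes and the chiral counter-anion-directed addition of ketene acetals to cyclic oxocarbenium ions; joining them in one enantioselective annulation of an acyclic aryloxy carbenium ion is the untested part. The only new stereocentre, C2, is under catalyst control: the anion shields one face of 9 inside its pocket, and nothing in the substrate biases the other. Two selectivities are needed, facial choice at C2 and closure at C4a ahead of capture of 10 (ethyl loss to the open-chain ester or addition of more 8). The first is secured by an apolar medium and low temperature that keep the ion pair tight, the second by the 7-methoxy group para to C4a, by C4a being the only unsubstituted ortho carbon of ring A and by the slow addition of 8. The second equivalent of 8 ends as ethyl acetate after taking up the acetate and the proton, which keeps achiral acetic acid from driving a racemic background reaction. C4 is delivered as a ketal, already at the ketone oxidation level.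

Step 5
Reactants: 11 (2S)-2-(3-benzyloxy-4,5-dimethoxyphenyl)-4,4-diethoxy-7,8-dimethoxychromane
Product: 12 (2S)-2-(3-benzyloxy-4,5-dimethoxyphenyl)-7,8-dimethoxychroman-4-one
Conditions: 0.5 M aq. HCl, THF, 0 °C to rt
Reagents that add atoms: water O
Why: Acid-catalysed ketal hydrolysis: the C4 cation is stabilised by the para 7-methoxy group and by O1, so dilute acid at or below room temperature suffices. C2 is not involved and no base is present, so the configuration, the C2–O1 bond and the benzyl ether should be untouched.

Step 6
Reactants: 12 (2S)-2-(3-benzyloxy-4,5-dimethoxyphenyl)-7,8-dimethoxychroman-4-one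
Product: 13 (2S)-2-(3-hydroxy-4,5-dimethoxyphenyl)-7,8-dimethoxychroman-4-one
Conditions: H2 (1 atm), 10% Pd/C, EtOAc, rt, stopped at full conversion
Reagents that add atoms: none
Why: Catalytic hydrogenolysis of a benzyl aryl ether under neutral conditions, which avoids the base-induced ring opening that would racemise C2. The primary O–CH2Ph bond should be cleaved well before the hindered secondary C2–O1 bond or the conjugated ketone reacts.

## Compound list

1 | 3-hydroxy-4,5-dimethoxybenzoic acid | COc1cc(C(=O)O)cc(O)c1OC | starting material
2 | benzyl 3-benzyloxy-4,5-dimethoxybenzoate | COc1cc(C(=O)OCc2ccccc2)cc(OCc2ccccc2)c1OC | intermediate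
3 | 3-benzyloxy-4,5-dimethoxybenzoic acid | COc1cc(C(=O)O)cc(OCc2ccccc2)c1OC | intermediate
4 | 2,3-dimethoxyphenol | COc1cccc(O)c1OC | starting material
5 | 2,3-dimethoxyphenyl 3-benzyloxy-4,5-dimethoxybenzoate | COc1cc(C(=O)Oc2cccc(OC)c2OC)cc(OCc2ccccc2)c1OC | intermediate
6 | racemic diisobutyl[(3-benzyloxy-4,5-dimethoxyphenyl)(2,3-dimethoxyphenoxy)methoxy]aluminium (aluminium hemiacetal) | COc1cc(C(O[Al](CC(C)C)CC(C)C)Oc2cccc(OC)c2OC)cc(OCc2ccccc2)c1OC | intermediate
7 | racemic (3-benzyloxy-4,5-dimethoxyphenyl)(2,3-dimethoxyphenoxy)methyl acetate | COc1cc(C(OC(C)=O)Oc2cccc(OC)c2OC)cc(OCc2ccccc2)c1OC | intermediate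
8 | ketene diethyl acetal (1,1-diethoxyethene) | C=C(OCC)OCC | starting material
9 | [(3-benzyloxy-4,5-dimethoxyphenyl)methylidene](2,3-dimethoxyphenyl)oxonium ion (aryloxy carbenium ion, achiral, paired with the chiral anion) | COc1cc(C=[O+]c2cccc(OC)c2OC)cc(OCc2ccccc2)c1OC | intermediate
10 | (3S)-3-(3-benzyloxy-4,5-dimethoxyphenyl)-3-(2,3-dimethoxyphenoxy)-1,1-diethoxypropan-1-ylium ion | COc1cc([C@@H](Oc2cccc(OC)c2OC)CC(OCC)=[O+]CC)cc(OCc2ccccc2)c1OC | intermediate
11 | (2S)-2-(3-benzyloxy-4,5-dimethoxyphenyl)-4,4-diethoxy-7,8-dimethoxychromane | COc1cc([C@@H]2CC(OCC)(OCC)c3ccc(OC)c(OC)c3O2)cc(OCc2ccccc2)c1OC | intermediate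
12 | (2S)-2-(3-benzyloxy-4,5-dimethoxyphenyl)-7,8-dimethoxychroman-4-one | COc1cc([C@@H]2CC(=O)c3ccc(OC)c(OC)c3O2)cc(OCc2ccccc2)c1OC | intermediate
13 | (2S)-2-(3-hydroxy-4,5-dimethoxyphenyl)-7,8-dimethoxychroman-4-one | COc1cc([C@@H]2CC(=O)c3ccc(OC)c(OC)c3O2)cc(O)c1OC | target

## Step count and least certain steps

Total: 6 steps. Longest linear sequence: 6 steps (1 to 13); 4 and 8 enter as purchased materials at steps 2 and 4.

**Step 4 (key step, proposed new method).**
- What may go wrong: poor facial selectivity, because the acyclic cation can react as a loose ion pair, through more than one C=O geometry, or under catalysis by an achiral acid. The ketene acetal can also be lost to protonation and cationic oligomerisation before it meets 9. The C4 cation can lose an ethyl group to give the open-chain ester before ring closure. The product ketal can re-ionise under the acid.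
- Fallback with known chemistry, from 3 and 4, returning at 12:
  - 4 is C-acetylated ortho to the hydroxyl (AcOH, BF3·OEt2, 90 °C, Fries type) to 1-(2-hydroxy-3,4-dimethoxyphenyl)ethanone F1.
  - F1 is esterified with 3 (EDC·HCl, DMAP) to the aryl ester F2.
  - Baker–Venkataraman acyl shift (KOt-Bu, THF) gives the 1,3-diketone F3.
  - Acid cyclodehydration (TsOH, toluene, 80 °C) gives the flavone F4, the same compound as A1.
  - Enantioselective hydrogenation of the C2=C3 bond (chiral ruthenium N-heterocyclic carbene catalyst from Ru(cod)(2-methylallyl)2, a chiral imidazolinium salt and KOt-Bu, under H2) gives 12 together with some over-reduced cis-flavan-4-ol F5.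
  - Dess–Martin oxidation of the mixture converges on 12.

**Step 3.**
- What may go wrong: the aluminate may collapse before acetylation, since an aryloxide leaves more easily than an alkoxide. This would lead to aldehyde, over-reduction and aryl acetate. The acetoxy ether may also ionise or hydrolyse on handling.
- Fallback from 5, returning at 7:
  - i-Bu2AlH (1.1 equiv, −78 °C) followed by aqueous work-up deliberately lets the hemiacetal collapse to 3-benzyloxy-4,5-dimethoxybenzaldehyde F6, with recovery of 4.
  - Acetyl chloride with catalytic ZnCl2 adds across the C=O bond to give the α-chlorobenzyl acetate F7 (acyl halide addition to an aldehyde).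
  - F7 alkylates 4 at oxygen (K2CO3, MeCN, 0 °C; phenoxide alkylation by an α-haloalkyl ester) to give 7.

**Step 6.**
- What may go wrong: over-reduction, either by hydrogenolytic opening of the benzylic C2–O1 bond or by reduction of the C4 ketone.
- Fallback from 12, returning at 13: non-reductive debenzylation with BCl3 and pentamethylbenzene as cation scavenger in CH2Cl2 at −78 °C. This cleaves the benzyl ether by Lewis acid-assisted ionisation and should leave the methyl ethers and ring C intact at that temperature. It makes no new intermediate.

## Further compounds

F1 | step 4 | 1-(2-hydroxy-3,4-dimethoxyphenyl)ethanone | COc1ccc(C(C)=O)c(O)c1OC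
F2 | step 4 | 6-acetyl-2,3-dimethoxyphenyl 3-benzyloxy-4,5-dimethoxybenzoate | COc1cc(C(=O)Oc2c(C(C)=O)ccc(OC)c2OC)cc(OCc2ccccc2)c1OC
F3 | step 4 | 1-(3-benzyloxy-4,5-dimethoxyphenyl)-3-(2-hydroxy-3,4-dimethoxyphenyl)propane-1,3-dione | COc1cc(C(=O)CC(=O)c2ccc(OC)c(OC)c2O)cc(OCc2ccccc2)c1OC
F4 | step 4 | 2-(3-benzyloxy-4,5-dimethoxyphenyl)-7,8-dimethoxy-4H-chromen-4-one | COc1cc(C2=CC(=O)c3ccc(OC)c(OC)c3O2)cc(OCc2ccccc2)c1OC
F5 | step 4 | (2S,4S)-2-(3-benzyloxy-4,5-dimethoxyphenyl)-7,8-dimethoxychroman-4-ol (cis) | COc1cc([C@@H]2C[C@H](O)c3ccc(OC)c(OC)c3O2)cc(OCc2ccccc2)c1OC
F6 | step 3 | 3-benzyloxy-4,5-dimethoxybenzaldehyde | COc1cc(C=O)cc(OCc2ccccc2)c1OC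
F7 | step 3 | racemic chloro(3-benzyloxy-4,5-dimethoxyphenyl)methyl acetate | COc1cc(C(Cl)OC(C)=O)cc(OCc2ccccc2)c1OC
F0 | step 6 | none | none
A1 | alternative 1 | 3'-benzyloxy-4',5',7,8-tetramethoxyflavone | COc1cc(C2=CC(=O)c3ccc(OC)c(OC)c3O2)cc(OCc2ccccc2)c1OC
A2 | alternative 1 | 6-iodo-2,3-dimethoxyphenol | COc1ccc(I)c(O)c1OC
A3 | alternative 1 | 1-benzyloxy-5-ethynyl-2,3-dimethoxybenzene | COc1cc(C#C)cc(OCc2ccccc2)c1OC
A4 | alternative 2 | (2S,4S)-cis-3'-benzyloxy-4,4',5',7,8-pentamethoxyflavan | COc1cc([C@@H]2C[C@H](OC)c3ccc(OC)c(OC)c3O2)cc(OCc2ccccc2)c1OC
A5 | alternative 2 | 6-(dimethoxymethyl)-2,3-dimethoxyphenol | COc1ccc(C(OC)OC)c(O)c1OC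
A6 | alternative 2 | 1-benzyloxy-5-ethenyl-2,3-dimethoxybenzene | COc1cc(C=C)cc(OCc2ccccc2)c1OC
A7 | alternative 2 | 2,3-dimethoxy-6-(methoxymethylidene)cyclohexa-2,4-dien-1-one (4-methoxy ortho-quinone methide) | COC=C1C=CC(OC)=C(OC)C1=O
A8 | alternative 3 | (2S)-3'-benzyloxy-4',5',7,8-tetramethoxyflavanone ethylene ketal | COc1cc([C@@H]2CC3(OCCO3)c3ccc(OC)c(OC)c3O2)cc(OCc2ccccc2)c1OC
A9 | alternative 3 | (1S)-1-(3-benzyloxy-4,5-dimethoxyphenyl)-2-[2-(2-bromo-3,4-dimethoxyphenyl)-1,3-dioxolan-2-yl]ethanol | COc1cc([C@@H](O)CC2(OCCO2)c2ccc(OC)c(OC)c2Br)cc(OCc2ccccc2)c1OC
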